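At early times in Saturday's flask, at 0 °C, the starting material falls between 0.667 h and 2.00 h as a first-order decay with k = 1.17 h⁻¹, while the product levels off near 8.5 %. Monday's flask, at 33 °C, has 0.7 % left at 0.200 h, so its k is at least about 24.8 h⁻¹, and its product sits near 0.3 %, barely above the scatter.

| flask | starting material | temperature | remark | time |
|---|---|---|---|---|
| Saturday's | 0.014 M | 0 °C | run made earlier |  |
| Monday's | 0.022 M | 33 °C | run made earlier |  |
| red | 0.010 M | 5 °C |  | 12 h |
| teal | 0.010 M | 45 °C |  | 12 h |
| blue | 0.010 M | −15 °C |  | 12 h |
| violet | 0.010 M | 25 °C |  | 12 h |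

| run | time / h | product / % | starting material / % |
|---|---|---|---|
| Saturday's | 0.667 | 4.3 | 44.5 |
| Saturday's | 2.00 | 8.1 | 9.3 |
| Saturday's | 3.00 | 8.8 | 2.7 |
| Saturday's | 5.00 | 8.1 | 0 |
| Saturday's | 8.00 | 8.6 | 0 |
| Saturday's | 10.0 | 8.5 | 0 |
| Monday's | 0.200 | 0 | 0.7 |
| Monday's | 0.333 | 0.7 | 0 |
| Monday's | 0.500 | 0.4 | 0 |
| Monday's | 1.00 | 0.2 | 0 |
| Monday's | 1.50 | 0.3 | 0.2 |
| Monday's | 2.50 | 0.3 | 0 |

(each reading ± 0.3 percentage points)

- the numbers in the tables scatter by 0.3 percentage points (one standard deviation)

- the flask that comes out highest in amount of product, in percent of the starting material charged, or "all alike" when all lie within 1.5 percentage points (red / teal / blue / violet / all alike)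
- product at the end, in percent of the starting material charged, red
- product at the end, in percent of the starting material charged, teal
- product at the end, in percent of the starting material charged, blue
- product at the end, in percent of the starting material charged, violet

Blue lies below Saturday's by 0.455 of the span between the two runs. A straight line in ln k against temperature, drawn through Monday's lower limit, therefore gives the ceiling rate for blue, k = 0.294 h⁻¹, and you can use it on any reading of that flask, since c of starting material falls as exp(−kt). Over 12 h that makes θ = kt = 3.52 lifetimes.

Now take two extremes. The same line, applied to the selectivity factor r (product over everything else), runs from 0.0929 on Saturday and 0.00301 on Monday to 0.442 in blue, a share of 30.6 %. A very long flask reaches that share, and a very short one reaches the share times θ. Blue lies between them, so put the first answer back in: with at least 2.96 % left, I expect 29.7 %. Red, at 5 °C, gets a share of 5.24 %, less than blue, so I commit to blue.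

The forecast, a little above my figure for blue, says blue with 33 %, and red 5.2 %, violet 0.7 %, teal 0.1 %: “Blue should be highest”.

The flask gives blue: blue 18.8 %, red 5.62 %, violet 0.641 %, teal 0.0633 %.

    intermediate A → intermediate C (k = 0.00490 min⁻¹, Ea = 80.0 kJ mol⁻¹)
    starting material → intermediate B (k = 0.0260 min⁻¹, Ea = 75.0 kJ mol⁻¹)
    intermediate C ⇌ intermediate B (K = 1.60, k = 0.00320 min⁻¹, Ea = 85.0 kJ mol⁻¹, ΔH = −51.0 kJ mol⁻¹)
    intermediate B ⇌ product (K = 0.100, k = 0.0310 min⁻¹, Ea = 83.0 kJ mol⁻¹, ΔH = −49.0 kJ mol⁻¹)
    starting material → intermediate A (k = 0.0110 min⁻¹, Ea = 78.0 kJ mol⁻¹)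
    (constants at 5 °C)

In blue, 12.3 % of the starting material stands at 12.0 h, above the floor that k set, and the product lies 11 percentage points under my figure. Half of the turnover of starting material into intermediate B is done by 3.30 h, and half of the turnover of intermediate B into product by 5.58 h. The step between intermediate B and product runs both ways, and in blue its relaxation half-life of 2.05 h is short against the 12 h of the run; at 12.0 h intermediate B holds 44.4 % beside 18.8 % of product.

Read the same blue flask at 3.0 h: k leaves at least 41.4 % of the starting material. The flask holds 59.2 %, with 4.01 % of product.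

(The earlier runs and the new flask are calculated with constants of no real substance, noise included.)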